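**Plan**

- Retrosynthesis: the pyranone is opened at O1–C2 to an o-hydroxyaryl 1,3-diketone, then C4a–C4 and C4–C3 are cut together, so C4 becomes carbon monoxide between a mirror-symmetric aryl iodide and 2-methoxy-1-phenylethanone.
- Enabling feature: C4 is an isolated carbonyl carbon bonded only to C4a of ring A (flanked by the oxygens on C5 and C8a) and to the methoxylated C3 of ring C, so it can be inserted as CO between an aryl electrophile and a ketone enolate.
- Forward order: ring A is fully oxygenated and iodinated from 1,2,3-trimethoxybenzene (steps 1–4), the C4–C3–C2–phenyl chain is attached in one carbonylative coupling (step 5), and ring C closes last (step 6).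
- Regiochemistry: the two acetal-protected oxygens beside the iodide are equivalent, so whichever phenol closes the ring, the other becomes the chelated 5-OH and no methyl ether has to be cleaved.
- Stereochemistry: the target is achiral; the methoxylated carbon of the diketone and the two sp3 carbons of the transient hemiketal form without control and disappear on aromatisation.

Key step: step 5

Remark on the chemistry: flavone numbering (O1, C2, C3, C4, C4a, C5–C8, C8a) is used for target atoms; the electron-rich phenol 4 is assumed to need an argon atmosphere.

**Route**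

Step 1
Reactants: 1 1,2,3-trimethoxybenzene
Product: 2 1,5-dibromo-2,3,4-trimethoxybenzene
Conditions: NBS (2.2 equiv), MeCN, rt then 50 °C
Reagents that add atoms: N-bromosuccinimide, O=C1CCC(=O)N1Br
Why: Electrophilic aromatic bromination should go to C4 and C6, each ortho to one outer methoxyl and para to the other, because C5 is activated only by the twisted central methoxyl.

Step 2
Reactants: 2 1,5-dibromo-2,3,4-trimethoxybenzene
Product: 4 4,5,6-trimethoxybenzene-1,3-diol, via dilithium bis-borate complex 3 (not isolated)
Conditions: B(OiPr)3 (3 equiv), n-BuLi (2.3 equiv, added last), toluene/THF, −78 °C to rt; then AcOH, 30% aq H2O2 (2.2 equiv), 0 °C to rt, argon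
Reagents that add atoms: hydrogen peroxide, OO
Why: Lithium–bromine exchange is faster than attack of n-BuLi on the borate ester, so each aryllithium is trapped as it forms (in situ quench borylation), and peroxide then turns both C–B bonds into C–O bonds at the same positions (ipso-hydroxylation of arylborates).

Step 3
Reactants: 4 4,5,6-trimethoxybenzene-1,3-diol
Product: 5 1,2,3-trimethoxy-4,6-bis(methoxymethoxy)benzene
Conditions: MOMCl (2.6 equiv), iPr2NEt (3.5 equiv), CH2Cl2, 0 °C to rt
Reagents that add atoms: chloromethyl methyl ether, COCCl
Why: O-Alkylation of both phenols by the alpha-chloro ether under amine base (methoxymethyl acetal protection) should be clean, and these acetals are chosen because they direct the next lithiation and are removed by the acid of step 6.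

Step 4
Reactants: 5 1,2,3-trimethoxy-4,6-bis(methoxymethoxy)benzene
Product: 7 2-iodo-4,5,6-trimethoxy-1,3-bis(methoxymethoxy)benzene, via aryllithium 6 (not isolated)
Conditions: n-BuLi (1.2 equiv), THF, 0 °C, 1 h; then I2 (1.3 equiv), −78 °C to rt
Reagents that add atoms: iodine, II
Why: Directed ortho-metalation should occur at the only ring hydrogen, which lies between two lithium-chelating acetal oxygens, and the aryllithium is then trapped by iodine to give the fully substituted iodide.

Step 5
Reactants: 7 2-iodo-4,5,6-trimethoxy-1,3-bis(methoxymethoxy)benzene; 8 2-methoxy-1-phenylethan-1-one; 9 carbon monoxide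
Product: 12 2-methoxy-1-phenyl-3-[3,4,5-trimethoxy-2,6-bis(methoxymethoxy)phenyl]propane-1,3-dione (racemic at the enolisable methoxylated carbon), via sodium enolate 10 (not isolated), via sodium diketonate 11 (not isolated)
Conditions: 8 (2.2 equiv), NaN(SiMe3)2 (2.2 equiv), THF, 0 °C; then 7 (1 equiv), Pd(dba)2 (5 mol %), 1,3-bis(diphenylphosphino)propane (6 mol %), CO (1 atm), 65 °C; AcOH (2.5 equiv), 0 °C
Reagents that add atoms: none
Why: Zerovalent palladium inserts into the C–I bond of 7, and migratory insertion of CO gives a divalent aroylpalladium iodide in which the metal sits one atom further from the two ortho acetal groups. Enolate 10 displaces iodide and reductive elimination from the carbon-bound enolate forms C4–C3, so C4a–C4 and C4–C3 are both made in one catalytic cycle. A second equivalent of 10 deprotonates the product at once to diketonate 11, which resists further acylation and is released as 12 by the acetic acid quench. The closest known reaction type is the palladium-catalysed carbonylative alpha-arylation of aryl alkyl ketones with aryl iodides to 1,3-diketones. No ring closes, and the only new stereocentre (the methoxylated carbon of 12) is uncontrolled, enolisable and destroyed in step 6. The step needs CO uptake before enolate coupling and C- rather than O-acylation: the two ortho substituents slow direct aryl–enolate reductive elimination, the chelating bisphosphine under CO favours the acyl pathway, and any enol ester would be transacylated by excess 10 to the more stable 11.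

Step 6
Reactants: 12 2-methoxy-1-phenyl-3-[3,4,5-trimethoxy-2,6-bis(methoxymethoxy)phenyl]propane-1,3-dione
Product: 15 5-hydroxy-3,6,7,8-tetramethoxyflavone, via diphenol diketone 13 (not isolated), via 2-hydroxyflavanone hemiketal 14 (not isolated)
Conditions: 3 M HCl in MeOH, 60 °C
Reagents that add atoms: none
Why: Acid-catalysed acetal solvolysis frees both phenols, either of these equivalent hydroxyls adds to the benzoyl carbonyl in a 6-exo-trig closure forming O1–C2, and loss of water aromatises the pyranone (cyclodehydration of an o-hydroxyaryl 1,3-diketone, as at the end of a Baker–Venkataraman flavone synthesis), leaving the other hydroxyl as the hydrogen-bonded 5-OH.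

**Compound list**

1 | 1,2,3-trimethoxybenzene | COc1cccc(OC)c1OC | starting material
2 | 1,5-dibromo-2,3,4-trimethoxybenzene (4,6-dibromo-1,2,3-trimethoxybenzene) | COc1c(OC)c(OC)c(Br)cc1Br | intermediate
3 | dilithium (4,5,6-trimethoxy-1,3-phenylene)bis[tri(propan-2-yloxy)borate], not isolated | [Li+].[Li+].COc1c(OC)c(OC)c([B-](OC(C)C)(OC(C)C)OC(C)C)cc1[B-](OC(C)C)(OC(C)C)OC(C)C | intermediate
4 | 4,5,6-trimethoxybenzene-1,3-diol | COc1c(OC)c(OC)c(O)cc1O | intermediate
5 | 1,2,3-trimethoxy-4,6-bis(methoxymethoxy)benzene | COCOc1cc(OCOC)c(OC)c(OC)c1OC | intermediate
6 | [3,4,5-trimethoxy-2,6-bis(methoxymethoxy)phenyl]lithium, not isolated | [Li]c1c(OCOC)c(OC)c(OC)c(OC)c1OCOC | intermediate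
7 | 2-iodo-4,5,6-trimethoxy-1,3-bis(methoxymethoxy)benzene | COCOc1c(I)c(OCOC)c(OC)c(OC)c1OC | intermediate
8 | 2-methoxy-1-phenylethan-1-one | COCC(=O)c1ccccc1 | starting material
9 | carbon monoxide | [C-]#[O+] | starting material
10 | sodium (Z)-2-methoxy-1-phenylethen-1-olate (chelated geometry expected), not isolated | [Na+].CO/C=C(\[O-])c1ccccc1 | intermediate
11 | sodium enolate of 12 (delocalised diketonate), not isolated | [Na+].COCOc1c(C(=O)C(OC)=C([O-])c2ccccc2)c(OCOC)c(OC)c(OC)c1OC | intermediate
12 | 2-methoxy-1-phenyl-3-[3,4,5-trimethoxy-2,6-bis(methoxymethoxy)phenyl]propane-1,3-dione (racemic, enolisable centre) | COCOc1c(C(=O)C(OC)C(=O)c2ccccc2)c(OCOC)c(OC)c(OC)c1OC | intermediate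
13 | 1-(2,6-dihydroxy-3,4,5-trimethoxyphenyl)-2-methoxy-3-phenylpropane-1,3-dione (racemic), not isolated | COc1c(OC)c(O)c(C(=O)C(OC)C(=O)c2ccccc2)c(O)c1OC | intermediate
14 | 2,5-dihydroxy-3,6,7,8-tetramethoxy-2-phenyl-2,3-dihydro-4H-chromen-4-one (racemic mixture of diastereomers, configuration not controlled), not isolated | COc1c(OC)c(O)c2c(c1OC)OC(O)(c1ccccc1)C(OC)C2=O | intermediate
15 | 5-hydroxy-3,6,7,8-tetramethoxyflavone (5-hydroxy-3,6,7,8-tetramethoxy-2-phenyl-4H-chromen-4-one) | COc1c(OC)c(O)c2c(=O)c(OC)c(-c3ccccc3)oc2c1OC | target

**Count and risks**

Total steps: 6. Longest linear sequence: 6 steps (1 to 15); 8 and 9 enter at step 5.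

Steps most likely to fail:

Step 5. Oxidative addition of the crowded, electron-rich iodide may be slow enough for CO to tie up zerovalent palladium as inactive carbonyl species, or the enolate may couple before CO is taken up. The fallback sets out from 5. It is lithiated as in step 4 to 6 and treated with N,2-dimethoxy-N-methylacetamide (Weinreb ketone synthesis, THF, −78 °C to 0 °C, AcOH quench). This should give 2-methoxy-1-[3,4,5-trimethoxy-2,6-bis(methoxymethoxy)phenyl]ethan-1-one F1. Its lithium enolate (LiN(SiMe3)2, 2.2 equiv, THF, −78 °C) is then C-benzoylated with 1-benzoyl-1H-benzotriazole (crossed Claisen-type acylation, AcOH quench), and the route is rejoined at 12. In this variant the enolate attacks an unhindered benzoyl donor rather than the crowded aroyl carbon.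

Step 2. The second lithium–bromine exchange on the anionic mono-borate may lag, giving protonated or butylated arenes, and the peroxide may over-oxidise the very electron-rich resorcinol towards a quinone. The fallback sets out from 2. Miyaura borylation (B2pin2, PdCl2(dppf), KOAc, 1,4-dioxane, 90 °C) should give the isolable 2,2'-(4,5,6-trimethoxy-1,3-phenylene)bis(4,4,5,5-tetramethyl-1,3,2-dioxaborolane) F2. After purification it is oxidised with a measured amount of H2O2 in THF/AcOH at 0 °C, and the route is rejoined at 4.

Step 6. Methanolysis of the 1,3-diketone (retro-Claisen cleavage) may compete with ring closure in hot methanolic acid, or closure may stall at the hemiketal. The fallback sets out from 12 and separates deprotection from ring closure. The acetals are removed without a nucleophilic solvent by ZnBr2 and propane-1-thiol in CH2Cl2 at 0 °C (thiol-mediated transacetalisation), and the diphenol 13 (in equilibrium with 14) is isolated. Water is then removed with catalytic p-toluenesulfonic acid in toluene under azeotropic distillation, and the route is rejoined at 15. No compound outside the list is made (F0).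

**Further compounds**

F1 | step 5 | 2-methoxy-1-[3,4,5-trimethoxy-2,6-bis(methoxymethoxy)phenyl]ethan-1-one | COCOc1c(C(=O)COC)c(OCOC)c(OC)c(OC)c1OC
F2 | step 2 | 2,2'-(4,5,6-trimethoxy-1,3-phenylene)bis(4,4,5,5-tetramethyl-1,3,2-dioxaborolane) | COc1c(OC)c(OC)c(B2OC(C)(C)C(C)(C)O2)cc1B1OC(C)(C)C(C)(C)O1
F0 | step 6 | none | none
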